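**Retrosynthetic overview**
- The target is a trans-fused bicycle: ring A (ten-membered carbocycle C1–C10) and ring B (α-methylene-γ-butyrolactone O–C6–C7–C11–C12). Ring B is formed first (Evans aldol/lactonization), ring A second.
- Enabling feature: C14 (CH2OH) sits on C10 of the C1=C10 olefin, whose other allylic carbon is C2. The unit HO–C14–C10=C1–C2 is therefore a 4-substituted but-2-en-1-ol, the retron of distal opening of a 2-vinyloxirane (oxirane C10–C14, vinyl C1=C2). C3 is a plain ring CH2 that can carry two removable sulfonyl groups.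
- Key disconnection C2–C3 (ring A): Pd(PPh3)4-catalysed cycloisomerization of an acyclic vinyl epoxide bearing a C3 bis(phenylsulfonyl)methyl group. It closes ring A, fixes the C1=C10 geometry and releases the C14 hydroxyl; the sulfones are then removed.
- Other disconnections: O8 ester; C11=C13 (Eschenmoser methylenation); C8–C9 (asymmetric isoprenylation, then C10=C14 epoxidation); C6–C7 (Evans syn-aldol, sets C6 and C7); C3–C4 (organocatalytic Michael addition of bis(phenylsulfonyl)methane, sets C4); C4=C5 (cross-metathesis).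

Key step: step 10

Remark: locants follow the germacranolide skeleton (C14 on C10, C15 on C4, C13 = exocyclic methylene, "13-nor" = lactone α-carbon still CH2); the oxirane carbon C10 in 14 and 15 and C11 in 19 and 20 are carried as epimer mixtures because both centres become sp2 later.

**Step 1**
Reactants: 1 allyloxy(tert-butyl)dimethylsilane; 2 (E)-but-2-enal (crotonaldehyde)
Product: 3 (E)-4-(tert-butyldimethylsilyloxy)but-2-enal
Conditions: 2 (3 equiv), Hoveyda–Grubbs second-generation catalyst [RuCl2(H2IMes)(=CH-C6H4-2-OiPr)] (2 mol%), CH2Cl2, 40 °C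
Reagents that add atoms: none
Why: Olefin cross-metathesis of a terminal allyl ether with an enal favours the cross product and gives the conjugated E-olefin under thermodynamic control, with loss of propene.

**Step 2**
Reactants: 3 (E)-4-(tert-butyldimethylsilyloxy)but-2-enal; 4 bis(phenylsulfonyl)methane
Product: 5 (3S)-3-(silyloxymethyl)-4,4-bis(phenylsulfonyl)butanal
Conditions: (S)-α,α-diphenylprolinol trimethylsilyl ether (10 mol%), toluene, rt
Reagents that add atoms: none
Why: Iminium-ion-catalysed asymmetric Michael addition in which the bis-sulfonyl carbon adds to C4 of the E-iminium ion on the face opposite the CPh2(OSiMe3) group of the (S)-catalyst, which sets C4 (S) and installs the later C3 nucleophile.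

**Step 3**
Reactants: 6 (4S)-4-benzyl-1,3-oxazolidin-2-one; 7 methyl 4-chloro-4-oxobutanoate
Product: 8 N-(3-methoxycarbonylpropanoyl)oxazolidinone
Conditions: n-BuLi, THF, −78 °C; then 7, −78 → 0 °C
Reagents that add atoms: none
Why: N-acylation of the lithiated oxazolidinone by the acid chloride, which is far more electrophilic than the methyl ester.

**Step 4**
Reactants: 8 N-(3-methoxycarbonylpropanoyl)oxazolidinone; 5 (3S)-3-(silyloxymethyl)-4,4-bis(phenylsulfonyl)butanal
Product: 10 trans-lactone imide (ring B), via syn-aldol adduct 9 (not isolated)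
Conditions: 8, Bu2BOTf, iPr2NEt, CH2Cl2, 0 °C; 5, −78 → 0 °C; pH 7 buffer, MeOH, H2O2; crude adduct, PPTS (cat.), CH2Cl2, rt
Reagents that add atoms: none
Why: Evans syn-aldol reaction in which the Z-boron enolate of the imide reacts through a Zimmerman–Traxler chair and the (S)-benzyl auxiliary selects the aldehyde face, setting C6 (R) and C7 together; acid-catalysed lactonization of the γ-hydroxy ester then closes ring B as the trans-lactone.

**Step 5**
Reactants: 10 trans-lactone imide
Product: 11 S-ethyl thioester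
Conditions: EtSH, n-BuLi, THF, 0 °C; then aq. NH4Cl
Reagents that add atoms: ethanethiol, CCS
Why: Thiolysis of the N-acyloxazolidinone, in which the soft thiolate attacks the exocyclic imide carbonyl (C8) and releases the auxiliary while the lactone stays closed.

**Step 6**
Reactants: 11 S-ethyl thioester
Product: 12 lactone aldehyde (C8 = CHO)
Conditions: Et3SiH, Pd/C (10 wt%), acetone, rt
Reagents that add atoms: none
Why: Fukuyama reduction of the thioester to the aldehyde under neutral conditions that should spare the lactone, the silyl ether and the sulfones and should not epimerize C7 (trans-disposed, the favoured arrangement).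

**Step 7**
Reactants: 12 lactone aldehyde
Product: 13 homoallylic alcohol with 2-substituted buta-1,3-diene
Conditions: B-isoprenyldiisopinocampheylborane from (−)-α-pinene [isoprene, potassium 2,2,6,6-tetramethylpiperidide; (+)-Ipc2BOMe; BF3·OEt2], Et2O/THF, −78 °C; then pH 7 buffer, H2O2, 0 °C
Reagents that add atoms: B-(2-methylidenebut-3-en-1-yl)diisopinocampheylborane, C=CC(=C)CB([C@H]1C[C@H]2C[C@@H]([C@@H]1C)C2(C)C)[C@H]1C[C@H]2C[C@@H]([C@@H]1C)C2(C)C
Why: Brown asymmetric allylboration (isoprenylation) through a closed six-membered chair transition state, in which the isopinocampheyl groups derived from (−)-α-pinene direct the isoprenyl unit to the Re face of the C8 aldehyde (reagent control), setting C8 (R) and bringing in C9, C10, C14, C1 and C2.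

**Step 8**
Reactants: 13 homoallylic alcohol
Product: 14 epoxy alcohol (2-alkyl-2-vinyloxirane)
Conditions: VO(acac)2 (5 mol%), t-BuOOH, CH2Cl2, 0 °C → rt
Reagents that add atoms: tert-butyl hydroperoxide, CC(C)(C)OO
Why: Hydroxyl-directed vanadium-catalysed epoxidation, in which the C8 hydroxyl delivers the peroxide to the homoallylic, more electron-rich 1,1-disubstituted C10=C14 bond and leaves the vinyl group C1=C2 alone; the new centre C10 forms as a mixture, which does not matter because it is planarized in step 10.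

**Step 9**
Reactants: 14 epoxy alcohol
Product: 15 triethylsilyl ether (cyclization precursor)
Conditions: Et3SiCl, imidazole, DMF, 0 °C
Reagents that add atoms: chlorotriethylsilane, CC[Si](Cl)(CC)CC
Why: Silylation of the secondary C8 hydroxyl, which blocks O-alkylation in step 10 and translactonization in the basic steps 11 and 13, with a group removable later beside primary TBS ethers.

**Step 10**
Reactants: 15 triethylsilyl ether (cyclization precursor)
Product: 16 ring A/ring B bicycle with C3 bis-sulfone and free C14 hydroxyl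
Conditions: Pd(PPh3)4 (5 mol%), dppe (10 mol%), THF, 65 °C, 0.02 M
Reagents that add atoms: none
Why: Zerovalent palladium ionizes the 2-alkyl-2-vinyloxirane with inversion to a zwitterionic π-allylpalladium alkoxide (C10–C1–C2), whose C14 alkoxide deprotonates the bis(phenylsulfonyl)methyl C3–H, so that carbanion and electrophile arise as one ion pair without added base and combine at the unsubstituted terminus C2. The closest known reaction type is the Tsuji–Trost alkylation in its vinyl-epoxide cycloisomerization form, which is used to close medium and large carbocycles with sulfone-stabilized carbanions at ordinary concentration. Ring A is closed in a 10-membered ring closure at the distal allyl terminus (formal SN2′ opening); attack at C10 would need an eight-membered ring and a quaternary centre. No stereocentre is created (C3 bears two identical sulfonyl groups and both C10 epimers of 15 give the same π-allyl connectivity), so C4, C6, C7 and C8 are carried through unchanged. The one stereochemical element made, the C1=C10 geometry (C14 trans to C2, that is C9 and C2 cis in the ring), is controlled by the preferred syn position of the CH2O– substituent on the π-allyl terminus and by the ring size, since only the ring-cis olefin fits a ten-membered ring comfortably. The selectivity needed is C-alkylation at C2 in competition with O-alkylation, β-hydride loss to a diene and oligomerization; it is secured by the silyl group on O8, by the acidity of the bis-sulfone (the only proton source for the alkoxide) and by the intramolecular ion pair, which acts as a template.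

**Step 11**
Reactants: 16 bicycle with C3 bis-sulfone
Product: 17 desulfonylated bicycle (C3 = CH2)
Conditions: Na(Hg) (6%), Na2HPO4, MeOH/THF, −20 → 0 °C
Reagents that add atoms: none
Why: Reductive desulfonylation by single-electron transfer removes both activating groups from C3 as sulfinate under buffered conditions that should leave the lactone, the silyl ethers and the isolated olefin intact.

**Step 12**
Reactants: 17 desulfonylated bicycle
Product: 18 14,15-bis-TBS ether
Conditions: TBSCl, imidazole, DMF, rt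
Reagents that add atoms: tert-butyl(chloro)dimethylsilane, CC(C)(C)[Si](C)(C)Cl
Why: Silylation of the primary allylic C14 hydroxyl, so that later only O8 can be acylated.

**Step 13**
Reactants: 18 14,15-bis-TBS ether
Product: 21 α-methylene lactone, via Mannich base 19 (not isolated), via ammonium iodide 20 (not isolated)
Conditions: LiN(iPr)2, THF, −78 °C; CH2=NMe2+ I−, −78 °C → rt; crude amine, MeI, MeOH, rt; then aq. NaHCO3, CH2Cl2
Reagents that add atoms: N,N-dimethylmethyleneiminium iodide (Eschenmoser's salt), C=[N+](C)C.[I-]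
Why: Eschenmoser methylenation, in which a Mannich reaction of the lactone lithium enolate (the only acidic C–H left) introduces C13 and quaternization followed by base-induced Hofmann-type elimination gives the exocyclic C11=C13 olefin; the configuration at C11 is irrelevant.

**Step 14**
Reactants: 21 α-methylene lactone
Product: 22 C8 alcohol
Conditions: HF·pyridine, pyridine, THF, 0 °C
Reagents that add atoms: none
Why: Chemoselective desilylation, the secondary triethylsilyl ether being cleaved by buffered HF much faster than the two primary tert-butyldimethylsilyl ethers.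

**Step 15**
Reactants: 22 C8 alcohol
Product: 23 8-O-methacrylate
Conditions: methacrylic anhydride, Et3N, DMAP, CH2Cl2, rt
Reagents that add atoms: methacrylic anhydride, C=C(C)C(=O)OC(=O)C(C)=C
Why: DMAP-catalysed acylation (nucleophilic acyl transfer) of the only free hydroxyl, O8, with retention at C8.

**Step 16**
Reactants: 23 8-O-methacrylate
Product: 24 CNP0546547.2
Conditions: HF·pyridine, THF, 0 °C → rt
Reagents that add atoms: none
Why: Fluoride-mediated cleavage of both primary TBS ethers under mildly acidic conditions that should neither add to the two acrylate-type acceptors nor move the ester.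

**Compound list**

1 | allyloxy(tert-butyl)dimethylsilane | C=CCO[Si](C)(C)C(C)(C)C | starting material
2 | (E)-but-2-enal (crotonaldehyde) | C/C=C/C=O | starting material
3 | (E)-4-{[tert-butyl(dimethyl)silyl]oxy}but-2-enal | O=C/C=C/CO[Si](C)(C)C(C)(C)C | intermediate
4 | bis(phenylsulfonyl)methane | O=S(=O)(CS(=O)(=O)c1ccccc1)c1ccccc1 | starting material
5 | (3S)-3-({[tert-butyl(dimethyl)silyl]oxy}methyl)-4,4-bis(phenylsulfonyl)butanal | O=S(=O)(c1ccccc1)C(S(=O)(=O)c1ccccc1)[C@H](CO[Si](C)(C)C(C)(C)C)CC=O | intermediate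
6 | (4S)-4-benzyl-1,3-oxazolidin-2-one | O=C1N[C@@H](Cc2ccccc2)CO1 | starting material
7 | methyl 4-chloro-4-oxobutanoate | COC(=O)CCC(Cl)=O | starting material
8 | methyl 4-[(4S)-4-benzyl-2-oxo-1,3-oxazolidin-3-yl]-4-oxobutanoate | COC(=O)CCC(=O)N1[C@@H](Cc2ccccc2)COC1=O | intermediate
9 | methyl (3S,4R,6S)-3-{[(4S)-4-benzyl-2-oxo-1,3-oxazolidin-3-yl]carbonyl}-6-({[tert-butyl(dimethyl)silyl]oxy}methyl)-4-hydroxy-7,7-bis(phenylsulfonyl)heptanoate (syn-aldol adduct) | O=S(=O)(c1ccccc1)C(S(=O)(=O)c1ccccc1)[C@H](CO[Si](C)(C)C(C)(C)C)C[C@@H](O)[C@H](CC(=O)OC)C(=O)N1[C@@H](Cc2ccccc2)COC1=O | intermediate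
10 | (4S)-4-benzyl-3-{[(2R,3S)-2-[(2S)-2-({[tert-butyl(dimethyl)silyl]oxy}methyl)-3,3-bis(phenylsulfonyl)propyl]-5-oxooxolan-3-yl]carbonyl}-1,3-oxazolidin-2-one (trans-lactone, ring B) | O=S(=O)(c1ccccc1)C(S(=O)(=O)c1ccccc1)[C@H](CO[Si](C)(C)C(C)(C)C)C[C@H]1OC(=O)C[C@@H]1C(=O)N1[C@@H](Cc2ccccc2)COC1=O | intermediate
11 | S-ethyl (2R,3S)-2-[(2S)-2-({[tert-butyl(dimethyl)silyl]oxy}methyl)-3,3-bis(phenylsulfonyl)propyl]-5-oxooxolane-3-carbothioate | O=S(=O)(c1ccccc1)C(S(=O)(=O)c1ccccc1)[C@H](CO[Si](C)(C)C(C)(C)C)C[C@H]1OC(=O)C[C@@H]1C(=O)SCC | intermediate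
12 | (2R,3S)-2-[(2S)-2-({[tert-butyl(dimethyl)silyl]oxy}methyl)-3,3-bis(phenylsulfonyl)propyl]-5-oxooxolane-3-carbaldehyde | O=S(=O)(c1ccccc1)C(S(=O)(=O)c1ccccc1)[C@H](CO[Si](C)(C)C(C)(C)C)C[C@H]1OC(=O)C[C@@H]1C=O | intermediate
13 | (4R,5R)-5-[(2S)-2-({[tert-butyl(dimethyl)silyl]oxy}methyl)-3,3-bis(phenylsulfonyl)propyl]-4-[(1R)-1-hydroxy-3-methylidenepent-4-en-1-yl]oxolan-2-one | O=S(=O)(c1ccccc1)C(S(=O)(=O)c1ccccc1)[C@H](CO[Si](C)(C)C(C)(C)C)C[C@H]1OC(=O)C[C@@H]1[C@H](O)CC(=C)C=C | intermediate
14 | (4R,5R)-5-[(2S)-2-({[tert-butyl(dimethyl)silyl]oxy}methyl)-3,3-bis(phenylsulfonyl)propyl]-4-[(1R)-2-(2-ethenyloxiran-2-yl)-1-hydroxyethyl]oxolan-2-one (both epimers at the oxirane carbon) | O=S(=O)(c1ccccc1)C(S(=O)(=O)c1ccccc1)[C@H](CO[Si](C)(C)C(C)(C)C)C[C@H]1OC(=O)C[C@@H]1[C@H](O)CC1(C=C)CO1 | intermediate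
15 | (4S,5R)-5-[(2S)-2-({[tert-butyl(dimethyl)silyl]oxy}methyl)-3,3-bis(phenylsulfonyl)propyl]-4-[(1R)-2-(2-ethenyloxiran-2-yl)-1-(triethylsilyloxy)ethyl]oxolan-2-one (both epimers at the oxirane carbon) | O=S(=O)(c1ccccc1)C(S(=O)(=O)c1ccccc1)[C@H](CO[Si](C)(C)C(C)(C)C)C[C@H]1OC(=O)C[C@@H]1[C@H](O[Si](CC)(CC)CC)CC1(C=C)CO1 | intermediate
16 | (1(10)E,4S,6R,7S,8R)-15-{[tert-butyl(dimethyl)silyl]oxy}-14-hydroxy-3,3-bis(phenylsulfonyl)-8-(triethylsilyloxy)-13-norgermacr-1(10)-en-12,6-olide | CC[Si](CC)(CC)O[C@@H]1C/C(CO)=C\CC(S(=O)(=O)c3ccccc3)(S(=O)(=O)c3ccccc3)[C@H](CO[Si](C)(C)C(C)(C)C)C[C@H]2OC(=O)C[C@H]12 | intermediate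
17 | (1(10)E,4S,6R,7S,8R)-15-{[tert-butyl(dimethyl)silyl]oxy}-14-hydroxy-8-(triethylsilyloxy)-13-norgermacr-1(10)-en-12,6-olide | CC[Si](CC)(CC)O[C@@H]1C/C(CO)=C\CC[C@H](CO[Si](C)(C)C(C)(C)C)C[C@H]2OC(=O)C[C@H]12 | intermediate
18 | (1(10)E,4S,6R,7S,8R)-14,15-bis{[tert-butyl(dimethyl)silyl]oxy}-8-(triethylsilyloxy)-13-norgermacr-1(10)-en-12,6-olide | CC[Si](CC)(CC)O[C@@H]1C/C(CO[Si](C)(C)C(C)(C)C)=C\CC[C@H](CO[Si](C)(C)C(C)(C)C)C[C@H]2OC(=O)C[C@H]12 | intermediate
19 | (1(10)E,4S,6R,7S,8R)-14,15-bis{[tert-butyl(dimethyl)silyl]oxy}-13-(dimethylamino)-8-(triethylsilyloxy)germacr-1(10)-en-12,6-olide (C11 epimers; Mannich base) | CC[Si](CC)(CC)O[C@@H]1C/C(CO[Si](C)(C)C(C)(C)C)=C\CC[C@H](CO[Si](C)(C)C(C)(C)C)C[C@H]2OC(=O)C(CN(C)C)[C@H]12 | intermediate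
20 | trimethylammonium iodide of 19 (13-trimethylammonio derivative, C11 epimers) | CC[Si](CC)(CC)O[C@@H]1C/C(CO[Si](C)(C)C(C)(C)C)=C\CC[C@H](CO[Si](C)(C)C(C)(C)C)C[C@H]2OC(=O)C(C[N+](C)(C)C)[C@H]12.[I-] | intermediate
21 | (1(10)E,4S,6R,7S,8R)-14,15-bis{[tert-butyl(dimethyl)silyl]oxy}-8-(triethylsilyloxy)germacra-1(10),11(13)-dien-12,6-olide | CC[Si](CC)(CC)O[C@@H]1C/C(CO[Si](C)(C)C(C)(C)C)=C\CC[C@H](CO[Si](C)(C)C(C)(C)C)C[C@H]2OC(=O)C(=C)[C@H]12 | intermediate
22 | (1(10)E,4S,6R,7R,8R)-14,15-bis{[tert-butyl(dimethyl)silyl]oxy}-8-hydroxygermacra-1(10),11(13)-dien-12,6-olide (same spatial arrangement; the C7 descriptor changes only through CIP ranking) | O[C@@H]1C/C(CO[Si](C)(C)C(C)(C)C)=C\CC[C@H](CO[Si](C)(C)C(C)(C)C)C[C@H]2OC(=O)C(=C)[C@H]12 | intermediate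
23 | (1(10)E,4S,6R,7S,8R)-14,15-bis{[tert-butyl(dimethyl)silyl]oxy}-8-(2-methylprop-2-enoyloxy)germacra-1(10),11(13)-dien-12,6-olide | C=C(C)C(=O)O[C@@H]1C/C(CO[Si](C)(C)C(C)(C)C)=C\CC[C@H](CO[Si](C)(C)C(C)(C)C)C[C@H]2OC(=O)C(=C)[C@H]12 | intermediate
24 | (1(10)E,4S,6R,7S,8R)-14,15-dihydroxy-8-(2-methylprop-2-enoyloxy)germacra-1(10),11(13)-dien-12,6-olide (CNP0546547.2) | C=C(C)C(=O)O[C@@H]1C/C(CO)=C\CC[C@H](CO)C[C@H]2OC(=O)C(=C)[C@H]12 | target

**Step count and risks**

Total step count: 16. Longest linear sequence: 15 steps (steps 1, 2 and 4–16; step 3 prepares imide 8 separately).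

Steps most likely to fail:

1. Step 10 (ring A closure). The π-allylpalladium intermediate may lose a β-hydrogen to give a diene, or couple intermolecularly, faster than the hindered tertiary carbanion closes the ten-membered ring. Fallback, setting out from 15 and returning at 16: the vinyl epoxide of 15 is opened with LiBr and AcOH in THF to the rearranged primary bromide, the E-allylic bromide F1. The same C2–C3 bond is then closed by classical base-mediated intramolecular alkylation of the bis-sulfonyl carbanion (Cs2CO3, DMF, high dilution, slow addition), which should give 16. The E geometry of F1 keeps the C14 hydroxyl away from C2.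

2. Step 7 (C8 carbinol). Facial selectivity may be poor if the chiral borane and the C7 stereocentre are mismatched, and the β-acyloxy aldehyde may undergo elimination during a slow addition. Fallback, setting out from 12 and returning at 13: unselective Barbier isoprenylation with 2-(bromomethyl)buta-1,3-diene and indium powder in THF/H2O gives the C8-epimeric carbinols F2. Dess–Martin oxidation converts both into the ketone F3. Catalyst-controlled CBS reduction ((S)-2-methyl-CBS-oxazaborolidine, catecholborane, toluene, −78 °C) should then deliver the 8R alcohol 13.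

3. Step 5 (auxiliary removal). The thiolate may act as a base, causing E1cB opening of the lactone (loss of O6 from the position β to the activated acyl group) or epimerization at C7. Fallback, setting out from 10 and returning at 12 (11 is bypassed): LiOH/H2O2 in THF/H2O cleaves the auxiliary to the carboxylic acid F4. BH3·SMe2 reduces the acid chemoselectively beside the lactone to the primary alcohol F5. Dess–Martin oxidation then gives aldehyde 12.

**Further compounds**

F1 | step 10 | (4S,5R)-4-[(1R,3E)-5-bromo-3-(hydroxymethyl)-1-(triethylsilyloxy)pent-3-en-1-yl]-5-[(2S)-2-({[tert-butyl(dimethyl)silyl]oxy}methyl)-3,3-bis(phenylsulfonyl)propyl]oxolan-2-one | O=S(=O)(c1ccccc1)C(S(=O)(=O)c1ccccc1)[C@H](CO[Si](C)(C)C(C)(C)C)C[C@H]1OC(=O)C[C@@H]1[C@H](O[Si](CC)(CC)CC)C/C(CO)=C\CBr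
F2 | step 7 | (4R,5R)-5-[(2S)-2-({[tert-butyl(dimethyl)silyl]oxy}methyl)-3,3-bis(phenylsulfonyl)propyl]-4-(1-hydroxy-3-methylidenepent-4-en-1-yl)oxolan-2-one (both epimers at the carbinol carbon C8) | O=S(=O)(c1ccccc1)C(S(=O)(=O)c1ccccc1)[C@H](CO[Si](C)(C)C(C)(C)C)C[C@H]1OC(=O)C[C@@H]1C(O)CC(=C)C=C
F3 | step 7 | (4S,5R)-5-[(2S)-2-({[tert-butyl(dimethyl)silyl]oxy}methyl)-3,3-bis(phenylsulfonyl)propyl]-4-(3-methylidenepent-4-enoyl)oxolan-2-one | O=S(=O)(c1ccccc1)C(S(=O)(=O)c1ccccc1)[C@H](CO[Si](C)(C)C(C)(C)C)C[C@H]1OC(=O)C[C@@H]1C(=O)CC(=C)C=C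
F4 | step 5 | (2R,3S)-2-[(2S)-2-({[tert-butyl(dimethyl)silyl]oxy}methyl)-3,3-bis(phenylsulfonyl)propyl]-5-oxooxolane-3-carboxylic acid | O=S(=O)(c1ccccc1)C(S(=O)(=O)c1ccccc1)[C@H](CO[Si](C)(C)C(C)(C)C)C[C@H]1OC(=O)C[C@@H]1C(=O)O
F5 | step 5 | (4R,5R)-5-[(2S)-2-({[tert-butyl(dimethyl)silyl]oxy}methyl)-3,3-bis(phenylsulfonyl)propyl]-4-(hydroxymethyl)oxolan-2-one | O=S(=O)(c1ccccc1)C(S(=O)(=O)c1ccccc1)[C@H](CO[Si](C)(C)C(C)(C)C)C[C@H]1OC(=O)C[C@@H]1CO
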